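The ratio of J to X is what is asked here, so I count in the share of X in X plus J. An even split, a share of one half, is the zero of my scale. The proposed steps are L and E giving X, the same step helped by X, and X going to J and back.

| flask | L | E | remark | time |
|---|---|---|---|---|
| alpha | 2 M | 2.4 M | run made earlier |  |
| epsilon | 2 M | 1.6 M | run made earlier |  |
| autumn | 2.0 M | 2.40 M | a closed flask charged with all of it at once and left for 5.0 min | 5.0 min |
| dusk | 2.0 M (fed, over 4.00 min) | 2.40 M | all but L at the start; L goes in evenly over 4.00 min, the run ends at 5.0 min | 5.0 min |
| midnight | 2.0 M | 2.40 M | one stirred flow tank at steady state, fed with the mixture as stated, mean residence time 5.0 min |  |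
| winter | 2.0 M | 2.40 M (fed, over 4.00 min) | all but E at the start; E goes in evenly over 4.00 min, the run ends at 5.0 min | 5.0 min |

- alpha (time / min: X / %, J / %): 0.667: 5.2, 1.2; 1.33: 28.5, 10.5; 2.00: 51.5, 22.4; 2.50: 58.0, 25.3; 3.00: 60.2, 29.6
- epsilon (time / min: X / %, J / %): 0.333: 1.9, 1.6; 1.00: 3.4, 1.9; 2.00: 25.1, 8.9; 3.00: 42.0, 16.4; 4.00: 48.8, 21.3

(readings scatter by 1 percentage point)

- the stated concentrations are those of everything mixed, before any reaction; amounts are the same in each set-up
- steps that have been proposed: L + E + X -> 2 X; L + E -> X; X <-> J
- the feed brings no volume worth counting
- the earlier runs were made in a closed, stirred flask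

- the set-up with the highest share of X in all that became X or J, at the outlet or at the end ("none" if the first two lie within 2 percentage points) (autumn / dusk / midnight / winter / none)
- share of X in all that became X or J, at the outlet or at the end, autumn
- share of X in all that became X or J, at the outlet or at the end, dusk
- share of X in all that became X or J, at the outlet or at the end, midnight
- share of X in all that became X or J, at the outlet or at the end, winter

I take two extreme versions. In the first, X and J exchange instantly, so the share sits at its thermodynamic-control value in every set-up. I read that value from the last readings: the alpha run gives 67.0% and the epsilon run gives 69.6%. Their mean is 68.3%, the equilibrium share, the share of X once X and J have stopped exchanging net.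

In the second version, J forms too slowly to matter, and the share stays near 100 percent.

The alpha run shows which version is closer. In the alpha run at 1.33 min, the J reading stands 1.9 percentage points below the amount the equilibrium share gives, against a scatter of 1 point. With the total rising as it does, J trails by about 0.112 min, which is a rough reading. That lag is shorter than the 1.00 min left after dosing ends, so I put autumn, dusk and winter near 68.3%.

In the midnight tank, washout competes with the lag. My reckoning there is 69.0%. That is a spread of 0.7 points against a margin of 2 points, so I commit to none.

The forecast gives 67% for autumn, 68.2% for dusk, 68.7% for midnight and 67.8% for winter, with best none. It says: “That caps the share at about 67%, whatever the vessel.”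

The flasks give 68.5% for autumn, 68.9% for dusk, 69.1% for midnight and 68.9% for winter, with best none.

    L + E + X → 2 X (k = 0.0190 M⁻² s⁻¹)
    L + E → X (k = 1.10 × 10⁻⁴ M⁻¹ s⁻¹)
    X ⇌ J (K = 0.460, k = 0.0560 s⁻¹)

Autumn stands 0.20 points from the equilibrium share I read. The way back from J to X holds it there. With that step struck out, the autumn share falls from 68.5% to 0.902%. Midnight, the second flask, gives 69.1%, and the tank's back-mixing is not what sets that value. The reverse step, J to X, carries the midnight share. Without that step, the midnight share is 5.62%.

The data are calculated on assumed constants; noise was put on by code.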